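**Plan**
1. Numbering: flavan O1, C2–C4, C4a–C8a; ring B C1'–C6'; chromene pyran O1'', C2'', C3'', C4'' (O1'' on C4', C4'' on C3'). Cuts: C6–C(CH3)2 of ring A (back to a 7-O-prenyl ether, aromatic Claisen); C3'–C4'' of the pyran, re-attached to C4' (back to a spiro 2,5-dihydrofuran); spiro C4'–O1'' (oxidative dearomatisation of a 5'-phenol); the two C2''–CH3 bonds (MeLi on a coumarin); O1–C2 (Mitsunobu); C2–C1' (aryllithium + lactone).
2. Enabling feature: O1'' (on C4') and the free hydroxyl (on C5') sit on neighbouring carbons of ring B, and C3' is the unsubstituted CH on the other side of C4'. Ring B is therefore the aromatised form of a cyclohexa-2,4-dienone (C5'=O) whose spiro carbon C4' carries O1'' and C4''; a 1,2-shift of C4'' to C3' expands the five-membered ring C4'–O1''–C2''–C3''=C4'' to the chromene and regenerates the 5'-hydroxyl.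
3. Forward: lactone 3 (ring A) and bromide 7 (ring B) are joined at C2–C1'; ring C is closed; ring B is formylated at C4', annulated to a coumarin and opened to the (Z)-allylic alcohol; the spiro five-membered ring is closed on C4' and expanded to the chromene; the Claisen shift installs the 1,1-dimethylallyl group last.
4. Stereochemistry: the only stereocentre, C2 (S), comes from asymmetric transfer hydrogenation of ketone 9 to the (R)-carbinol and inversion in the Mitsunobu closure; the spiro centre of 19 is transient and uncontrolled.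

Key step: step 14

Remark on the chemistry: prenyl = 3-methylbut-2-en-1-yl, TBS = tert-butyldimethylsilyl; 19 is assumed to be usable as the mixture of both epimers at its spiro carbon, because that centre disappears in step 14.

**Step 1**
Reactants: 1 umbelliferone (7-hydroxycoumarin)
Product: 2 7-hydroxychroman-2-one
Conditions: H2 (1 atm), 10% Pd/C, AcOH, rt
Reagents that add atoms: none
Why: Catalytic hydrogenation saturates only the conjugated C3=C4 bond of the coumarin; arene and lactone are inert under these conditions.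

**Step 2**
Reactants: 2 7-hydroxychroman-2-one
Product: 3 7-(prenyloxy)chroman-2-one
Conditions: prenyl bromide, K2CO3, acetone, rt
Reagents that add atoms: prenyl bromide (1-bromo-3-methylbut-2-ene), CC(C)=CCBr
Why: Williamson etherification of the phenoxide at the primary allylic bromide (SN2) should proceed without opening the lactone under weakly basic, anhydrous conditions.

**Step 3**
Reactants: 4 3-bromo-4-methylphenol
Product: 5 (3-bromo-4-methylphenoxy)(tert-butyl)dimethylsilane
Conditions: TBSCl, imidazole, DMF, rt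
Reagents that add atoms: tert-butyldimethylsilyl chloride, CC(C)(C)[Si](C)(C)Cl
Why: Standard silylation masks the phenol for the radical, Grignard and organolithium steps that follow.

**Step 4**
Reactants: 5 (3-bromo-4-methylphenoxy)(tert-butyl)dimethylsilane
Product: 6 [3-bromo-4-(bromomethyl)phenoxy](tert-butyl)dimethylsilane
Conditions: NBS, AIBN (cat.), PhCF3, 80 °C
Reagents that add atoms: N-bromosuccinimide, O=C1CCC(=O)N1Br
Why: Wohl–Ziegler radical bromination attacks the benzylic methyl group, the only position that gives a stabilised radical.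

**Step 5**
Reactants: 6 [3-bromo-4-(bromomethyl)phenoxy](tert-butyl)dimethylsilane
Product: 7 (3-bromo-4-prenylphenoxy)(tert-butyl)dimethylsilane
Conditions: Me2C=CHMgBr, CuI (10 mol %), THF, −40 → 0 °C
Reagents that add atoms: 2-methylprop-1-en-1-ylmagnesium bromide, CC(C)=C[Mg]Br
Why: Copper-catalysed coupling of a benzylic bromide with an alkenyl Grignard reagent (Kochi-type sp3–sp2 cross-coupling) builds the prenyl chain with the double bond in a defined position and leaves the aryl bromide untouched.

**Step 6**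
Reactants: 7 (3-bromo-4-prenylphenoxy)(tert-butyl)dimethylsilane, 3 7-(prenyloxy)chroman-2-one
Product: 9 1-[5-(TBSO)-2-prenylphenyl]-3-[2-hydroxy-4-(prenyloxy)phenyl]propan-1-one, via aryllithium 8 (not isolated)
Conditions: t-BuLi (2 equiv), Et2O, −78 °C; cannulated into 3, THF, −78 °C; aq. NH4Cl
Reagents that add atoms: none
Why: Bromine–lithium exchange followed by acyl substitution at the aryl ester carbonyl opens the lactone to the keto phenol; the lithium hemiketal alkoxide and the ortho prenyl group should hold back a second addition at −78 °C.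

**Step 7**
Reactants: 9 1-[5-(TBSO)-2-prenylphenyl]-3-[2-hydroxy-4-(prenyloxy)phenyl]propan-1-one
Product: 10 (1R)-1-[5-(TBSO)-2-prenylphenyl]-3-[2-hydroxy-4-(prenyloxy)phenyl]propan-1-ol
Conditions: RuCl[(R,R)-TsDPEN](p-cymene) (2 mol %), HCO2H/Et3N (5:2), EtOAc, 30 °C
Reagents that add atoms: none
Why: Noyori asymmetric transfer hydrogenation of the aryl alkyl ketone; the (R,R)-diamine catalyst delivers hydride to the face that gives the (R)-carbinol (aryl group oriented by the CH–π contact with the arene ligand), and isolated alkenes, silyl ether and phenol are not affected.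

**Step 8**
Reactants: 10 (1R)-1-[5-(TBSO)-2-prenylphenyl]-3-[2-hydroxy-4-(prenyloxy)phenyl]propan-1-ol
Product: 11 tert-butyldimethyl{3-[(2S)-7-(prenyloxy)chroman-2-yl]-4-prenylphenoxy}silane
Conditions: PPh3, DIAD, THF, 0 °C → rt
Reagents that add atoms: none
Why: Intramolecular Mitsunobu etherification closes ring C by 6-exo-tet SN2 attack of the phenol on the activated carbinol with inversion, so the (R)-alcohol gives the (S)-flavan; ring B carries no para oxygen at this stage, which disfavours ionisation of the benzylic carbon.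

**Step 9**
Reactants: 11 tert-butyldimethyl{3-[(2S)-7-(prenyloxy)chroman-2-yl]-4-prenylphenoxy}silane
Product: 12 3-[(2S)-7-(prenyloxy)chroman-2-yl]-4-prenylphenol
Conditions: TBAF, THF, 0 °C
Reagents that add atoms: none
Why: Fluoride cleaves the aryl silyl ether selectively; ethers, alkenes and the stereocentre are inert.

**Step 10**
Reactants: 12 3-[(2S)-7-(prenyloxy)chroman-2-yl]-4-prenylphenol
Product: 14 2-hydroxy-4-[(2S)-7-(prenyloxy)chroman-2-yl]-5-prenylbenzaldehyde, via hydroxymethylphenol 13 (not isolated)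
Conditions: MgCl2, Et3N, (CH2O)n, MeCN, 80 °C
Reagents that add atoms: paraformaldehyde (as formaldehyde), C=O
Why: Casnati–Skattebøl ortho-formylation: the magnesium phenoxide delivers formaldehyde to an ortho carbon (C4', because C6' is flanked by the chromanyl group and the para carbon is blocked), and the benzylic alcohol formed is oxidised by a second formaldehyde; ring A has no free hydroxyl and does not react.

**Step 11**
Reactants: 14 2-hydroxy-4-[(2S)-7-(prenyloxy)chroman-2-yl]-5-prenylbenzaldehyde
Product: 16 7-[(2S)-7-(prenyloxy)chroman-2-yl]-6-prenyl-2H-chromen-2-one, via acyl ylide 15 (not isolated)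
Conditions: Ph3P=C=C=O, toluene, 110 °C
Reagents that add atoms: (triphenylphosphoranylidene)ketene, O=C=C=P(c1ccccc1)(c1ccccc1)c1ccccc1
Why: The phenol adds to the cumulated ylide and the resulting acyl ylide closes by intramolecular Wittig olefination onto the neighbouring aldehyde, which enforces the cis alkene of the coumarin at a temperature below that of the aryl prenyl ether Claisen shift.

**Step 12**
Reactants: 16 7-[(2S)-7-(prenyloxy)chroman-2-yl]-6-prenyl-2H-chromen-2-one
Product: 18 2-[(1Z)-3-hydroxy-3-methylbut-1-en-1-yl]-5-[(2S)-7-(prenyloxy)chroman-2-yl]-4-prenylphenol, via enone phenolate 17 (not isolated)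
Conditions: MeLi (4 equiv), THF, −78 → −20 °C; aq. NH4Cl, 0 °C
Reagents that add atoms: methyllithium, [Li]C
Why: Two 1,2-additions of methyllithium to the lactone carbonyl (ring opening, then addition to the ketone) give the tertiary alcohol, and the Z geometry of the alkene is inherited from the coumarin ring.

**Step 13**
Reactants: 18 2-[(1Z)-3-hydroxy-3-methylbut-1-en-1-yl]-5-[(2S)-7-(prenyloxy)chroman-2-yl]-4-prenylphenol
Product: 19 2,2-dimethyl-9-prenyl-8-[(2S)-7-(prenyloxy)chroman-2-yl]-1-oxaspiro[4.5]deca-3,7,9-trien-6-one (both epimers at the spiro carbon)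
Conditions: PhI(OAc)2, NaHCO3, MeCN, −20 → 0 °C; filtered through Et3N-treated silica, used at once
Reagents that add atoms: none
Why: Oxidative dearomatisation of the phenol by a trivalent iodine reagent; the tertiary hydroxyl, held next to C4' by the Z alkene, should trap the electrophilic ortho carbon in a 5-exo-trig spiroetherification faster than external nucleophiles attack the para carbon C2', and the new spiro centre forms without control, which does not matter.

**Step 14**
Reactants: 19 2,2-dimethyl-9-prenyl-8-[(2S)-7-(prenyloxy)chroman-2-yl]-1-oxaspiro[4.5]deca-3,7,9-trien-6-one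
Product: 20 2,2-dimethyl-5-prenyl-6-[(2S)-7-(prenyloxy)chroman-2-yl]-2H-chromen-8-ol
Conditions: BF3·OEt2 (20 mol %), CH2Cl2, −78 → −30 °C; then Et3N
Reagents that add atoms: none
Why: Proposed new method: BF3 binds the C5' carbonyl oxygen of 19 and places positive charge on C3' of a hydroxypentadienyl cation; the alkenyl carbon C4'' then moves suprafacially from the spiro carbon C4' to C3', which leaves an oxocarbenium ion at C4' stabilised by O1'', and loss of the C3' proton aromatises ring B to the 2H-chromene with the hydroxyl restored on C5'. The closest known reaction type is the acid-promoted dienone–phenol rearrangement, namely the 1,2-shifts of 6,6-disubstituted cyclohexa-2,4-dienones and the ring expansion of spirocyclic para-quinol ethers (1-oxaspiro[4.5]decadienones) to chromanols; the shift of an alkenyl carbon in an ortho-quinol spiro-2,5-dihydrofuran to give a chromene has not been shown. No ring is closed by a cyclisation: the six-membered pyran arises from the five-membered dihydrofuran by ring expansion, C3' being inserted between C4' and C4'' through the 1,2-shift. No stereocentre is formed; the spiro centre is destroyed, so both epimers of 19 converge, and C2 is not part of the reacting system. The step needs migration of carbon and not of oxygen, and to C3' and not to the carbonyl carbon, which is secured by the lone pair of O1'' at the migration origin, by the high migratory aptitude of an sp2 carbon and by the aromatisation that only the shift to C3' allows; it also needs the tertiary allylic C2''–O1'' bond, the aryl prenyl ether and the benzylic C2–O1 bond to survive, hence a catalytic amount of Lewis acid at low temperature.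

**Step 15**
Reactants: 20 2,2-dimethyl-5-prenyl-6-[(2S)-7-(prenyloxy)chroman-2-yl]-2H-chromen-8-ol
Product: 22 kazinol H, via ortho-dienone 21 (not isolated)
Conditions: EtOH/H2O (4:1), sealed tube, 130 °C
Reagents that add atoms: none
Why: Aromatic Claisen rearrangement: the suprafacial [3,3] shift through a chair transition state bonds the tertiary allyl carbon to an ortho carbon, C6 being preferred over C8 (which lies between two oxygen substituents and is the usual minor site in chromans), and enolisation of the dienone restores ring A with the free 7-hydroxyl; the hydrogen-bonding solvent lowers the temperature needed and no stereocentre is touched.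

**Compound list**
1 | umbelliferone (7-hydroxy-2H-chromen-2-one) | O=c1ccc2ccc(O)cc2o1 | starting material
2 | 7-hydroxychroman-2-one | O=C1CCc2ccc(O)cc2O1 | intermediate
3 | 7-[(3-methylbut-2-en-1-yl)oxy]chroman-2-one | CC(C)=CCOc1ccc2CCC(=O)Oc2c1 | intermediate
4 | 3-bromo-4-methylphenol | Cc1ccc(O)cc1Br | starting material
5 | (3-bromo-4-methylphenoxy)(tert-butyl)dimethylsilane | Cc1ccc(O[Si](C)(C)C(C)(C)C)cc1Br | intermediate
6 | [3-bromo-4-(bromomethyl)phenoxy](tert-butyl)dimethylsilane | BrCc1ccc(O[Si](C)(C)C(C)(C)C)cc1Br | intermediate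
7 | [3-bromo-4-(3-methylbut-2-en-1-yl)phenoxy](tert-butyl)dimethylsilane | CC(C)=CCc1ccc(O[Si](C)(C)C(C)(C)C)cc1Br | intermediate
8 | {5-[(tert-butyldimethylsilyl)oxy]-2-(3-methylbut-2-en-1-yl)phenyl}lithium (not isolated) | [Li]c1cc(O[Si](C)(C)C(C)(C)C)ccc1CC=C(C)C | intermediate
9 | 1-{5-[(tert-butyldimethylsilyl)oxy]-2-prenylphenyl}-3-[2-hydroxy-4-(prenyloxy)phenyl]propan-1-one | CC(C)=CCOc1ccc(CCC(=O)c2cc(O[Si](C)(C)C(C)(C)C)ccc2CC=C(C)C)c(O)c1 | intermediate
10 | (1R)-1-{5-[(tert-butyldimethylsilyl)oxy]-2-prenylphenyl}-3-[2-hydroxy-4-(prenyloxy)phenyl]propan-1-ol | CC(C)=CCOc1ccc(CC[C@@H](O)c2cc(O[Si](C)(C)C(C)(C)C)ccc2CC=C(C)C)c(O)c1 | intermediate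
11 | tert-butyldimethyl{3-[(2S)-7-(prenyloxy)chroman-2-yl]-4-prenylphenoxy}silane | CC(C)=CCOc1ccc2CC[C@@H](c3cc(O[Si](C)(C)C(C)(C)C)ccc3CC=C(C)C)Oc2c1 | intermediate
12 | 3-[(2S)-7-(prenyloxy)chroman-2-yl]-4-prenylphenol | CC(C)=CCOc1ccc2CC[C@@H](c3cc(O)ccc3CC=C(C)C)Oc2c1 | intermediate
13 | 2-(hydroxymethyl)-5-[(2S)-7-(prenyloxy)chroman-2-yl]-4-prenylphenol (in the flask as its magnesium phenoxide; neutral form drawn; not isolated) | CC(C)=CCOc1ccc2CC[C@@H](c3cc(O)c(CO)cc3CC=C(C)C)Oc2c1 | intermediate
14 | 2-hydroxy-4-[(2S)-7-(prenyloxy)chroman-2-yl]-5-prenylbenzaldehyde | CC(C)=CCOc1ccc2CC[C@@H](c3cc(O)c(C=O)cc3CC=C(C)C)Oc2c1 | intermediate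
15 | 2-formyl-5-[(2S)-7-(prenyloxy)chroman-2-yl]-4-prenylphenyl (triphenylphosphoranylidene)acetate (not isolated) | CC(C)=CCOc1ccc2CC[C@@H](c3cc(OC(=O)C=P(c4ccccc4)(c4ccccc4)c4ccccc4)c(C=O)cc3CC=C(C)C)Oc2c1 | intermediate
16 | 7-[(2S)-7-(prenyloxy)chroman-2-yl]-6-prenyl-2H-chromen-2-one | CC(C)=CCOc1ccc2CC[C@@H](c3cc4OC(=O)C=Cc4cc3CC=C(C)C)Oc2c1 | intermediate
17 | lithium 2-[(1Z)-3-oxobut-1-en-1-yl]-5-[(2S)-7-(prenyloxy)chroman-2-yl]-4-prenylphenolate (not isolated) | CC(C)=CCOc1ccc2CC[C@@H](c3cc([O-])c(/C=C\C(C)=O)cc3CC=C(C)C)Oc2c1.[Li+] | intermediate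
18 | 2-[(1Z)-3-hydroxy-3-methylbut-1-en-1-yl]-5-[(2S)-7-(prenyloxy)chroman-2-yl]-4-prenylphenol | CC(C)=CCOc1ccc2CC[C@@H](c3cc(O)c(/C=C\C(C)(C)O)cc3CC=C(C)C)Oc2c1 | intermediate
19 | 2,2-dimethyl-9-prenyl-8-[(2S)-7-(prenyloxy)chroman-2-yl]-1-oxaspiro[4.5]deca-3,7,9-trien-6-one, both epimers at spiro C5 | CC(C)=CCOc1ccc2CC[C@@H](C3=CC(=O)C4(C=CC(C)(C)O4)C=C3CC=C(C)C)Oc2c1 | intermediate
20 | 2,2-dimethyl-5-prenyl-6-[(2S)-7-(prenyloxy)chroman-2-yl]-2H-chromen-8-ol | CC(C)=CCOc1ccc2CC[C@@H](c3cc(O)c4OC(C)(C)C=Cc4c3CC=C(C)C)Oc2c1 | intermediate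
21 | (2S)-2-(8-hydroxy-2,2-dimethyl-5-prenyl-2H-chromen-6-yl)-6-(2-methylbut-3-en-2-yl)-3,4-dihydro-2H-chromen-7(6H)-one, both epimers at C6 (not isolated) | C=CC(C)(C)C1C=C2CC[C@@H](c3cc(O)c4OC(C)(C)C=Cc4c3CC=C(C)C)OC2=CC1=O | intermediate
22 | kazinol H, (2S)-2-(8-hydroxy-2,2-dimethyl-5-prenyl-2H-chromen-6-yl)-6-(2-methylbut-3-en-2-yl)chroman-7-ol | C=CC(C)(C)c1cc2c(cc1O)O[C@H](c1cc(O)c3c(c1CC=C(C)C)C=CC(C)(C)O3)CC2 | target

**Count**
Total steps: 15. Longest linear sequence: 13 steps (4 → 22, steps 3–15); the branch from 1 contributes two steps before the union in step 6.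

**Steps most likely to fail**

1. Step 14 (ring expansion, the step with the new-method label). What may go wrong:
- heterolysis of the tertiary allylic C2''–O1'' bond instead of the 1,2-shift;
- migration of oxygen instead of carbon;
- a hydride shift from C2 to the cationic C1' with loss of configuration;
- Lewis-acid cleavage of the aryl prenyl ether;
- Diels–Alder dimerisation of the dienone before it rearranges.

Fallback, known reactions only (the pyran is built by the aryl propargyl ether route on an oxygen introduced through halogenation and borylation). The route is left at phenol 12 and rejoined at 20. Iodination of 12 at the less hindered ortho carbon C4' (I2, morpholine, CH2Cl2, 0 °C) should give ortho-iodophenol F1. Capping of the hydroxyl (TsCl, Et3N, DMAP) gives aryl tosylate F2, a group that cannot move to a neighbouring oxygen. Miyaura borylation (B2pin2, PdCl2(dppf), KOAc, dioxane, 80 °C) gives pinacol boronate F3, and oxidation (NaBO3, THF/H2O, rt) gives phenol F4, in which the oxygen on C4' is free and that on C5' is masked. Copper-catalysed alkylation with 3-chloro-3-methylbut-1-yne (DBU, CuCl2 cat., MeCN, 0 °C) gives propargyl ether F5. Heating (xylene, 130 °C) should bring about the propargyl Claisen shift to C3' (the only free ortho carbon), 1,5-hydrogen shift and oxa-6π closure to chromene tosylate F6. KOH in MeOH/THF at 60 °C cleaves the sulfonate and delivers 20.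

2. Step 13 (oxidative spirocyclisation). What may go wrong:
- acid-triggered cyclodehydration of 18 to the linear 2,2-dimethylchromene on the 5'-oxygen before the oxidant acts;
- capture of the oxidised ring at the para carbon C2' by acetate;
- oxidation of the electron-rich ring A;
- dimerisation of 19 on concentration.

Fallback (oxygen is delivered to C4' first and the ether ring is closed afterwards, so no tethered nucleophile has to intercept an oxidised arene). The route is left at 18 and rejoined at 19. Hydroxylative dearomatisation of 18 with stabilised 2-iodoxybenzoic acid (THF, rt, then aq. Na2S2O4), which transfers oxygen from pentavalent iodine to the substituted ortho carbon, should give ortho-quinol F7. Brief exposure to PPTS (cat., CH2Cl2, 0 °C) ionises the tertiary allylic alcohol, and the quinol hydroxyl closes the 2,5-dihydrofuran to give 19.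

3. Step 15 (Claisen shift). What may go wrong:
- [3,3] shift to C8 instead of C6;
- abnormal Claisen isomerisation, or cyclisation of the ortho-(1,1-dimethylallyl)phenol onto its own double bond, at the temperature needed;
- slow thermal erosion of the chromene and catechol monoether part, with no later step in which by-products could be removed.

Fallback (the sigmatropic step is moved in front of the ring B oxidation sequence and the 7-oxygen is then carried as a silyl ether). The route is left at coumarin 16 and rejoined at 22. Heating 16 (N,N-diethylaniline, 180 °C), in which the ring B oxygen is tied up as the lactone, should give hydroxy coumarin F8, from which any C8 isomer is separated. TBSOTf/2,6-lutidine gives silyl ether F9; MeLi as in step 12 gives diol F10; PhI(OAc)2/NaHCO3 as in step 13 gives spirodienone F11; BF3·OEt2 (cat.) as in step 14 gives chromenol F12, the aryl silyl ether being more acid-stable than the aryl prenyl ether it replaces. TBAF (THF, 0 °C) then gives 22.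

**Further compounds**
F1 | step 14 | 2-iodo-5-[(2S)-7-(prenyloxy)chroman-2-yl]-4-prenylphenol | CC(C)=CCOc1ccc2CC[C@@H](c3cc(O)c(I)cc3CC=C(C)C)Oc2c1
F2 | step 14 | 2-iodo-5-[(2S)-7-(prenyloxy)chroman-2-yl]-4-prenylphenyl 4-methylbenzenesulfonate | CC(C)=CCOc1ccc2CC[C@@H](c3cc(OS(=O)(=O)c4ccc(C)cc4)c(I)cc3CC=C(C)C)Oc2c1
F3 | step 14 | 5-[(2S)-7-(prenyloxy)chroman-2-yl]-4-prenyl-2-(4,4,5,5-tetramethyl-1,3,2-dioxaborolan-2-yl)phenyl 4-methylbenzenesulfonate | CC(C)=CCOc1ccc2CC[C@@H](c3cc(OS(=O)(=O)c4ccc(C)cc4)c(B4OC(C)(C)C(C)(C)O4)cc3CC=C(C)C)Oc2c1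
F4 | step 14 | 2-hydroxy-5-[(2S)-7-(prenyloxy)chroman-2-yl]-4-prenylphenyl 4-methylbenzenesulfonate | CC(C)=CCOc1ccc2CC[C@@H](c3cc(OS(=O)(=O)c4ccc(C)cc4)c(O)cc3CC=C(C)C)Oc2c1
F5 | step 14 | 2-[(2-methylbut-3-yn-2-yl)oxy]-5-[(2S)-7-(prenyloxy)chroman-2-yl]-4-prenylphenyl 4-methylbenzenesulfonate | CC(C)=CCOc1ccc2CC[C@@H](c3cc(OS(=O)(=O)c4ccc(C)cc4)c(OC(C)(C)C#C)cc3CC=C(C)C)Oc2c1
F6 | step 14 | 2,2-dimethyl-5-prenyl-6-[(2S)-7-(prenyloxy)chroman-2-yl]-2H-chromen-8-yl 4-methylbenzenesulfonate | CC(C)=CCOc1ccc2CC[C@@H](c3cc(OS(=O)(=O)c4ccc(C)cc4)c4OC(C)(C)C=Cc4c3CC=C(C)C)Oc2c1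
F7 | step 13 | 6-hydroxy-6-[(1Z)-3-hydroxy-3-methylbut-1-en-1-yl]-3-[(2S)-7-(prenyloxy)chroman-2-yl]-4-prenylcyclohexa-2,4-dien-1-one, both epimers at C6 | CC(C)=CCOc1ccc2CC[C@@H](C3=CC(=O)C(O)(/C=C\C(C)(C)O)C=C3CC=C(C)C)Oc2c1
F8 | step 15 | 7-[(2S)-7-hydroxy-6-(2-methylbut-3-en-2-yl)chroman-2-yl]-6-prenyl-2H-chromen-2-one | C=CC(C)(C)c1cc2CC[C@@H](c3cc4OC(=O)C=Cc4cc3CC=C(C)C)Oc2cc1O
F9 | step 15 | 7-[(2S)-7-[(tert-butyldimethylsilyl)oxy]-6-(2-methylbut-3-en-2-yl)chroman-2-yl]-6-prenyl-2H-chromen-2-one | C=CC(C)(C)c1cc2CC[C@@H](c3cc4OC(=O)C=Cc4cc3CC=C(C)C)Oc2cc1O[Si](C)(C)C(C)(C)C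
F10 | step 15 | 2-[(1Z)-3-hydroxy-3-methylbut-1-en-1-yl]-5-[(2S)-7-[(tert-butyldimethylsilyl)oxy]-6-(2-methylbut-3-en-2-yl)chroman-2-yl]-4-prenylphenol | C=CC(C)(C)c1cc2CC[C@@H](c3cc(O)c(/C=C\C(C)(C)O)cc3CC=C(C)C)Oc2cc1O[Si](C)(C)C(C)(C)C
F11 | step 15 | 8-[(2S)-7-[(tert-butyldimethylsilyl)oxy]-6-(2-methylbut-3-en-2-yl)chroman-2-yl]-2,2-dimethyl-9-prenyl-1-oxaspiro[4.5]deca-3,7,9-trien-6-one, both epimers at spiro C5 | C=CC(C)(C)c1cc2CC[C@@H](C3=CC(=O)C4(C=CC(C)(C)O4)C=C3CC=C(C)C)Oc2cc1O[Si](C)(C)C(C)(C)C
F12 | step 15 | 6-[(2S)-7-[(tert-butyldimethylsilyl)oxy]-6-(2-methylbut-3-en-2-yl)chroman-2-yl]-2,2-dimethyl-5-prenyl-2H-chromen-8-ol | C=CC(C)(C)c1cc2CC[C@@H](c3cc(O)c4OC(C)(C)C=Cc4c3CC=C(C)C)Oc2cc1O[Si](C)(C)C(C)(C)C
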